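**Retrosynthetic overview**

1. Ring A of kolanone is numbered C1(=O), C2 (benzoyl-bearing), C3 (C–OH), C4 (prenyl-bearing), C5(=O), C6 (quaternary). The enabling feature is that C6 sits between the two ring carbonyls C1 and C5 as a 2,2-dialkylmalonyl unit with no α-hydrogen, while C2–C3–C4 plus the exocyclic benzoyl carbon are a 1,3-diketone with two nucleophilic carbons; the ring is a cyclic tetraketide.
2. Key disconnection: C1–C2 and C4–C5 are cut together. The forward step is a biomimetic Claisen/Claisen (Dieckmann-type) cascade between the dianion of 7-methyl-1-phenyloct-6-ene-1,3-dione and an enantiopure 2-geranyl-2-prenylmalonic acid chloride 2,2-diphenylethyl ester. Ring A is the only ring; it is closed last and the step gives the target directly.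
3. The C6 stereocenter is set beforehand by enantioselective phase-transfer geranylation of a mixed tert-butyl/2,2-diphenylethyl prenylmalonate. It is carried into the ring because the acyl chloride meets the terminal carbanion (C4) and the ester meets the central carbon (C2).
4. The diketone comes from benzoylacetone and prenyl bromide; the malonate comes from mono-tert-butyl malonate, 2,2-diphenylethanol, prenyl bromide and geranyl bromide.

Key step: step 7

Remark: kolanone is drawn as one enol tautomer of a 2-benzoylcyclohexane-1,3,5-trione, so a route to the (6R)-trione reaches it, and the facial sense of the phase-transfer alkylation in step 4 is assumed to give (S)-10 with the (S,S)-catalyst (its (R,R)-enantiomer would be used otherwise).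

Step 1
Reactants: 1 1-phenylbutane-1,3-dione (benzoylacetone); 2 1-bromo-3-methylbut-2-ene (prenyl bromide)
Product: 4 7-methyl-1-phenyloct-6-ene-1,3-dione, via dilithium benzoylacetone dianion 3 (not isolated)
Conditions: LiN(iPr)2 (2.1 equiv), THF, −78 to 0 °C; then 2 (1.0 equiv), −78 °C to rt; 1 M aq HCl
Reagents that add atoms: none
Why: γ-Alkylation of a 1,3-diketone dianion, in which the terminal carbanion of 3 is much more nucleophilic than the central carbon and should displace bromide from the primary allylic carbon by SN2, with no stereocenter formed.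

Step 2
Reactants: 5 3-tert-butoxy-3-oxopropanoic acid (mono-tert-butyl malonate); 6 2,2-diphenylethanol
Product: 7 tert-butyl 2,2-diphenylethyl propanedioate
Conditions: N,N'-dicyclohexylcarbodiimide, 4-(dimethylamino)pyridine (cat.), CH2Cl2, 0 °C to rt
Reagents that add atoms: none
Why: Steglich esterification of the free acid of a malonic half-ester with a primary alcohol, which leaves the tert-butyl ester untouched and forms no stereocenter.

Step 3
Reactants: 7 tert-butyl 2,2-diphenylethyl propanedioate; 2 1-bromo-3-methylbut-2-ene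
Product: 8 1-tert-butyl 3-(2,2-diphenylethyl) 2-(3-methylbut-2-en-1-yl)propanedioate (racemic)
Conditions: K2CO3, DMF, rt (7 in slight excess)
Reagents that add atoms: none
Why: Malonate C-alkylation (SN2 at the primary allylic carbon) under mild carbonate conditions, where the slight excess of 7 should hold back dialkylation and the new stereocenter forms as a racemate that is planarized again in step 4.

Step 4
Reactants: 8 1-tert-butyl 3-(2,2-diphenylethyl) 2-(3-methylbut-2-en-1-yl)propanedioate; 9 (2E)-1-bromo-3,7-dimethylocta-2,6-diene (geranyl bromide)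
Product: 10 1-tert-butyl 3-(2,2-diphenylethyl) (2S)-2-[(2E)-3,7-dimethylocta-2,6-dien-1-yl]-2-(3-methylbut-2-en-1-yl)propanedioate
Conditions: (11bS,11'bS)-2,6-bis(3,4,5-trifluorophenyl)-3,3',5,5'-tetrahydro-4,4'-spirobi[dinaphtho[2,1-c:1',2'-e]azepin]-4-ium bromide (C56H34BrF6N, 5 mol%), 50% aq KOH, toluene, −40 °C
Reagents that add atoms: none
Why: Enantioselective phase-transfer-catalyzed α-alkylation of a mixed α-monosubstituted malonate, in which the chiral ammonium cation pairs with the planar enolate of racemic 8 and tells its two faces apart through the unlike tert-butyl and 2,2-diphenylethyl ester groups, so that the catalyst sets the quaternary stereocenter stereoconvergently as geranyl bromide reacts by SN2.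

Step 5
Reactants: 10 1-tert-butyl 3-(2,2-diphenylethyl) (2S)-2-[(2E)-3,7-dimethylocta-2,6-dien-1-yl]-2-(3-methylbut-2-en-1-yl)propanedioate
Product: 12 (2R)-3-(2,2-diphenylethoxy)-2-[(2E)-3,7-dimethylocta-2,6-dien-1-yl]-2-(3-methylbut-2-en-1-yl)-3-oxopropanoic acid, via trimethylsilyl ester 11 (not isolated)
Conditions: Me3SiOSO2CF3, 2,6-lutidine, CH2Cl2, 0 °C; then H2O, pH 4 buffer
Reagents that add atoms: none
Why: Silyl-triflate-mediated dealkylation of a tert-butyl ester (alkyl–oxygen fission with loss of 2-methylpropene, the base intercepting the acid) should spare the primary ester and the three trisubstituted alkenes, the silyl group of 11 is lost again on aqueous work-up, and the quaternary stereocenter is not touched.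

Step 6
Reactants: 12 (2R)-3-(2,2-diphenylethoxy)-2-[(2E)-3,7-dimethylocta-2,6-dien-1-yl]-2-(3-methylbut-2-en-1-yl)-3-oxopropanoic acid
Product: 13 2,2-diphenylethyl (2S)-3-chloro-2-[(2E)-3,7-dimethylocta-2,6-dien-1-yl]-2-(3-methylbut-2-en-1-yl)-3-oxopropanoate
Conditions: 1-chloro-N,N,2-trimethylprop-1-en-1-amine (1.2 equiv), CH2Cl2, 0 °C to rt; concentrate, use crude
Reagents that add atoms: 1-chloro-N,N,2-trimethylprop-1-en-1-amine, CC(C)=C(Cl)N(C)C
Why: Acid chloride formation with an α-chloroenamine under neutral conditions, which releases no HCl onto the acid-sensitive alkenes and cannot epimerize a stereocenter that has no α-hydrogen (the descriptor changes only because the priorities change).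

Step 7
Reactants: 4 7-methyl-1-phenyloct-6-ene-1,3-dione; 13 2,2-diphenylethyl (2S)-3-chloro-2-[(2E)-3,7-dimethylocta-2,6-dien-1-yl]-2-(3-methylbut-2-en-1-yl)-3-oxopropanoate
Product: 16 kolanone, via dilithium diketone dianion 14 (not isolated), via open-chain triketo ester 15 (not isolated)
Conditions: 4 (2.2 equiv), LiN(iPr)2 (4.4 equiv), THF, −78 to 0 °C; then 13 (1.0 equiv, slow addition), −78 °C to rt, then 40 °C; 1 M aq HCl, 0 °C
Reagents that add atoms: none
Why: The dianion 14 should attack the acyl chloride of 13 with its terminal carbon, the more nucleophilic of its two carbanionic sites, to make C4–C5; the excess of 14 then deprotonates the tetracarbonyl ester 15, whose central carbon (between the ketone and the benzoyl group) closes ring A by a Claisen attack on the 2,2-diphenylethyl ester, making C1–C2 and expelling the alkoxide. The closest known reaction types are the γ-acylation of 1,3-diketone dianions and the Claisen cyclization of 3,5,7-trioxo esters to acylphloroglucinols, which is also how the polyketide synthase is presumed to close this ring in the biosynthesis. Ring A closes in a 6-(enolendo)-exo-trig C-acylation; O-acylation to the six-membered enol lactone is reversible under the alkoxide conditions, whereas the C-acylated trione is trapped as its stabilized enolate, and the aldol mode that normally competes in polyketide cyclizations is blocked because C6 carries no hydrogen. No new stereocenter is formed: C6 is carried over from 13 because none of its bonds is broken and it cannot enolize, and the transient stereocenter at the prenyl-bearing carbon of 15 and all enolate geometries converge on the same enol. The step needs chemoselectivity (acyl chloride before ester) and regioselectivity (terminal before central carbon), since the reverse pairing would give the enantiomer; the reactivity gap between the acyl chloride and the hindered ester at −78 °C and between the two carbanionic sites of 14 should secure both.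

**Compound list**

1 | 1-phenylbutane-1,3-dione (benzoylacetone) | CC(=O)CC(=O)c1ccccc1 | starting material
2 | 1-bromo-3-methylbut-2-ene (prenyl bromide) | CC(C)=CCBr | starting material
3 | dilithium 1-phenylbuta-1,3-diene-1,3-diolate (enolate geometry undefined) | [Li+].[Li+].C=C([O-])C=C([O-])c1ccccc1 | intermediate
4 | 7-methyl-1-phenyloct-6-ene-1,3-dione | CC(C)=CCCC(=O)CC(=O)c1ccccc1 | intermediate
5 | 3-tert-butoxy-3-oxopropanoic acid (mono-tert-butyl malonate) | CC(C)(C)OC(=O)CC(=O)O | starting material
6 | 2,2-diphenylethanol | OCC(c1ccccc1)c1ccccc1 | starting material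
7 | tert-butyl 2,2-diphenylethyl propanedioate | CC(C)(C)OC(=O)CC(=O)OCC(c1ccccc1)c1ccccc1 | intermediate
8 | 1-tert-butyl 3-(2,2-diphenylethyl) 2-(3-methylbut-2-en-1-yl)propanedioate (racemic) | CC(C)=CCC(C(=O)OC(C)(C)C)C(=O)OCC(c1ccccc1)c1ccccc1 | intermediate
9 | (2E)-1-bromo-3,7-dimethylocta-2,6-diene (geranyl bromide) | CC(C)=CCC/C(C)=C/CBr | starting material
10 | 1-tert-butyl 3-(2,2-diphenylethyl) (2S)-2-[(2E)-3,7-dimethylocta-2,6-dien-1-yl]-2-(3-methylbut-2-en-1-yl)propanedioate | CC(C)=CCC/C(C)=C/C[C@](CC=C(C)C)(C(=O)OC(C)(C)C)C(=O)OCC(c1ccccc1)c1ccccc1 | intermediate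
11 | 2,2-diphenylethyl trimethylsilyl (2S)-2-[(2E)-3,7-dimethylocta-2,6-dien-1-yl]-2-(3-methylbut-2-en-1-yl)propanedioate | CC(C)=CCC/C(C)=C/C[C@](CC=C(C)C)(C(=O)O[Si](C)(C)C)C(=O)OCC(c1ccccc1)c1ccccc1 | intermediate
12 | (2R)-3-(2,2-diphenylethoxy)-2-[(2E)-3,7-dimethylocta-2,6-dien-1-yl]-2-(3-methylbut-2-en-1-yl)-3-oxopropanoic acid | CC(C)=CCC/C(C)=C/C[C@](CC=C(C)C)(C(=O)O)C(=O)OCC(c1ccccc1)c1ccccc1 | intermediate
13 | 2,2-diphenylethyl (2S)-3-chloro-2-[(2E)-3,7-dimethylocta-2,6-dien-1-yl]-2-(3-methylbut-2-en-1-yl)-3-oxopropanoate | CC(C)=CCC/C(C)=C/C[C@](CC=C(C)C)(C(=O)Cl)C(=O)OCC(c1ccccc1)c1ccccc1 | intermediate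
14 | dilithium 7-methyl-1-phenylocta-1,3,6-triene-1,3-diolate (enolate geometry undefined) | [Li+].[Li+].CC(C)=CCC=C([O-])C=C([O-])c1ccccc1 | intermediate
15 | 2,2-diphenylethyl (2R)-2-[(2E)-3,7-dimethylocta-2,6-dien-1-yl]-2,4-bis(3-methylbut-2-en-1-yl)-3,5,7-trioxo-7-phenylheptanoate (C4 epimers and enol tautomers) | CC(C)=CCC/C(C)=C/C[C@](CC=C(C)C)(C(=O)C(CC=C(C)C)C(=O)CC(=O)c1ccccc1)C(=O)OCC(c1ccccc1)c1ccccc1 | intermediate
16 | kolanone, (6R)-6-[(2E)-3,7-dimethylocta-2,6-dien-1-yl]-3-hydroxy-2-[(E)-hydroxy(phenyl)methylidene]-4,6-bis(3-methylbut-2-en-1-yl)cyclohex-3-ene-1,5-dione | CC(C)=CCC/C(C)=C/C[C@]1(CC=C(C)C)C(=O)C(CC=C(C)C)=C(O)/C(=C(\O)c2ccccc2)C1=O | target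

**Step count and risks**

Total step count: 7. Longest linear sequence: 6 steps (steps 2 to 7, from mono-tert-butyl malonate); step 1 is a one-step side branch.

Steps most likely to fail:

Step 7. What may go wrong: O-acylation or multiple acylation of the dianion, stalling of the ring closure at the open-chain stage, or retro-Claisen cleavage under the strongly basic one-pot conditions. Fallback: setting out from 4, the diketone would be silylated (Me3SiCl, Et3N; then LiN(iPr)2, Me3SiCl, THF, −78 °C) to its bis-silyl dienol ether, [(7-methyl-1-phenylocta-1,3,6-triene-1,3-diyl)bis(oxy)]bis(trimethylsilane) F1. As a neutral nucleophile F1 should be C-acylated at its terminal carbon by 13 (CH2Cl2, −78 to 20 °C, Me3SiOSO2CF3 cat. if needed), and aqueous work-up would give 15 as an isolated compound. A separate Claisen ring closure of 15 (LiN(SiMe3)2 or NaH, THF, 0 °C to rt) would then come back to the route at 16.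

Step 4. What may go wrong: poor facial selectivity of the ion pair with the larger α-prenyl substituent, or slow alkylation with competing ester hydrolysis. Fallback: setting out from 8, alkylation without the chiral salt (NaH, 9, THF/DMF, 0 °C to rt) would give the racemic diester, 1-tert-butyl 3-(2,2-diphenylethyl) 2-[(2E)-3,7-dimethylocta-2,6-dien-1-yl]-2-(3-methylbut-2-en-1-yl)propanedioate F2. Preparative chromatography on a chiral stationary phase (amylose tris(3,5-dimethylphenylcarbamate), supercritical CO2/alcohol) would separate it into the (2S)-diester and the (2R)-enantiomer of the diester F3, which is set aside. The route is rejoined at 10.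

Step 5. What may go wrong: cation- or acid-induced cyclization or tert-butylation of the trisubstituted alkenes, or incomplete dealkylation. Fallback: the tert-butyl ester is kept and the two ring bonds are made in the reverse order. Setting out from 10, saponification of the primary ester (KOH, MeOH/H2O) would give (2S)-3-tert-butoxy-2-[(2E)-3,7-dimethylocta-2,6-dien-1-yl]-2-(3-methylbut-2-en-1-yl)-3-oxopropanoic acid F4. The chloroenamine of step 6 would convert it into tert-butyl (2R)-3-chloro-2-[(2E)-3,7-dimethylocta-2,6-dien-1-yl]-2-(3-methylbut-2-en-1-yl)-3-oxopropanoate F5. C-acylation of the central carbon of 4 under soft enolization (MgCl2, Et3N, MeCN/CH2Cl2) would give tert-butyl (2S)-4-benzoyl-2-[(2E)-3,7-dimethylocta-2,6-dien-1-yl]-9-methyl-2-(3-methylbut-2-en-1-yl)-3,5-dioxodec-8-enoate F6. Its terminal carbanion (LiN(iPr)2, 3 equiv, THF, −78 °C to rt) should then close ring A by a Dieckmann-type attack on the tert-butyl ester, coming back to the route at 16 with the same configuration at C6.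

**Further compounds**

F1 | step 7 | [(7-methyl-1-phenylocta-1,3,6-triene-1,3-diyl)bis(oxy)]bis(trimethylsilane) (mixture of enol ether geometries) | CC(C)=CCC=C(O[Si](C)(C)C)C=C(O[Si](C)(C)C)c1ccccc1
F2 | step 4 | racemic 1-tert-butyl 3-(2,2-diphenylethyl) 2-[(2E)-3,7-dimethylocta-2,6-dien-1-yl]-2-(3-methylbut-2-en-1-yl)propanedioate | CC(C)=CCC/C(C)=C/CC(CC=C(C)C)(C(=O)OC(C)(C)C)C(=O)OCC(c1ccccc1)c1ccccc1
F3 | step 4 | 1-tert-butyl 3-(2,2-diphenylethyl) (2R)-2-[(2E)-3,7-dimethylocta-2,6-dien-1-yl]-2-(3-methylbut-2-en-1-yl)propanedioate | CC(C)=CCC/C(C)=C/C[C@@](CC=C(C)C)(C(=O)OC(C)(C)C)C(=O)OCC(c1ccccc1)c1ccccc1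
F4 | step 5 | (2S)-3-tert-butoxy-2-[(2E)-3,7-dimethylocta-2,6-dien-1-yl]-2-(3-methylbut-2-en-1-yl)-3-oxopropanoic acid | CC(C)=CCC/C(C)=C/C[C@](CC=C(C)C)(C(=O)OC(C)(C)C)C(=O)O
F5 | step 5 | tert-butyl (2R)-3-chloro-2-[(2E)-3,7-dimethylocta-2,6-dien-1-yl]-2-(3-methylbut-2-en-1-yl)-3-oxopropanoate | CC(C)=CCC/C(C)=C/C[C@](CC=C(C)C)(C(=O)OC(C)(C)C)C(=O)Cl
F6 | step 5 | tert-butyl (2S)-4-benzoyl-2-[(2E)-3,7-dimethylocta-2,6-dien-1-yl]-9-methyl-2-(3-methylbut-2-en-1-yl)-3,5-dioxodec-8-enoate | CC(C)=CCC/C(C)=C/C[C@](CC=C(C)C)(C(=O)OC(C)(C)C)C(=O)C(C(=O)CCC=C(C)C)C(=O)c1ccccc1
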